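**Retrosynthetic overview**

1. Target 19 ⇐ bicyclic vinyl iodide 15 + alkyne 16: the C11–C12 bond is made last by Negishi coupling, because the (E,E)-diene would not survive the peroxidation chemistry.
2. 15 ⇐ acyclic triene hydroxy enoate 11 in one flask: hydroperoxysilylation at C6, then the hydroperoxide closes the 1,2-dioxane by 6-exo oxa-Michael addition (first ring) and the C4 hydroxyl closes the γ-lactone (second ring).
3. 11 ⇐ α-hydroxy ester 9 (ester → aldehyde → Wittig) ⇐ diene 7 + methyl pyruvate 8 by catalytic asymmetric carbonyl-ene reaction (forms C4–C5, sets C4).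
4. 7 ⇐ (R)-3-bromo-2-methylpropan-1-ol 1 (source of C8) by copper coupling, iodination, alkynylation and carboalumination–iodination.

Assumption: comments use biogenetic numbering (C1 lactone carbonyl, C3 and C6 the peroxide-bearing carbons, C4 the lactone-oxygen carbon, C8 the side-chain methine, C10–C13 the diene); 1, 2, 8 and 16 are bought.

**Route**

Step 1
Reactants: 1 (R)-3-bromo-2-methylpropan-1-ol; 2 isopropenylmagnesium bromide
Product: 3 (S)-2,4-dimethylpent-4-en-1-ol
Conditions: 2 (3 equiv), CuI (10 mol %), THF, −30 °C to rt; NH4Cl (aq)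
Reagents that add atoms: none
Why: Copper-catalysed Grignard cross-coupling (Kochi type) of the primary bromide, run on the bromomagnesium alkoxide formed by the first equivalent of 2; the stereocentre (C8) is not involved.

Step 2
Reactants: 3 (S)-2,4-dimethylpent-4-en-1-ol
Product: 4 (4S)-5-iodo-2,4-dimethylpent-1-ene
Conditions: I2, PPh3, imidazole, CH2Cl2, 0 °C to rt
Reagents that add atoms: iodine, II
Why: Appel-type iodination of a primary alcohol; the stereocentre is untouched.

Step 3
Reactants: 4 (4S)-5-iodo-2,4-dimethylpent-1-ene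
Product: 5 (4S)-2,4-dimethylhept-1-en-6-yne
Conditions: LiC≡CH·H2NCH2CH2NH2, DMSO, rt
Reagents that add atoms: lithium acetylide–ethylenediamine complex, [Li+].[C-]#C.NCCN
Why: SN2 alkynylation of the primary iodide in DMSO; β-branching slows but does not block substitution and C8 is untouched.

Step 4
Reactants: 5 (4S)-2,4-dimethylhept-1-en-6-yne
Product: 7 (1E,4S)-1-iodo-2,4,6-trimethylhepta-1,6-diene, via alkenylalane 6 (not isolated)
Conditions: AlMe3 (2.5 equiv), Cp2ZrCl2 (25 mol %), CH2Cl2, rt; then I2, THF, −30 °C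
Reagents that add atoms: trimethylaluminium (AlMe3), C[Al](C)C; iodine, II
Why: Negishi zirconium-catalysed carboalumination adds Me–Al syn across the terminal alkyne only (the 1,1-disubstituted alkene is inert), and iodinolysis with retention fixes the E trisubstituted vinyl iodide.

Step 5
Reactants: 7 (1E,4S)-1-iodo-2,4,6-trimethylhepta-1,6-diene; 8 methyl pyruvate
Product: 9 methyl (2S,6S,8E)-2-hydroxy-9-iodo-2,6,8-trimethyl-4-methylidenenon-8-enoate
Conditions: 8 (2 equiv), [Cu((S,S)-t-Bu-box)](SbF6)2 (10 mol %), CH2Cl2, rt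
Reagents that add atoms: none
Why: Catalytic enantioselective carbonyl-ene reaction (Evans type): the pyruvate chelates the copper–bis(oxazoline) Lewis acid and the 1,1-disubstituted alkene attacks the exposed si face of the ketone, setting C4 as S under catalyst control (a trisubstituted ene regioisomer, if formed, gives the same C6 radical in step 7).

Step 6
Reactants: 9 methyl (2S,6S,8E)-2-hydroxy-9-iodo-2,6,8-trimethyl-4-methylidenenon-8-enoate
Product: 11 methyl (2E,4S,8S,10E)-4-hydroxy-11-iodo-4,8,10-trimethyl-6-methylideneundeca-2,10-dienoate, via hydroxy aldehyde 10 (not isolated)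
Conditions: i-Bu2AlH (2.2 equiv), CH2Cl2, −78 °C; then Ph3P=CHCO2Me, MeOH, −78 °C to rt
Reagents that add atoms: methyl (triphenylphosphoranylidene)acetate, COC(=O)C=P(c1ccccc1)(c1ccccc1)c1ccccc1
Why: Low-temperature aluminium hydride reduction stops at the chelated hemiacetal aluminate, and the released α-hydroxy aldehyde is trapped in the same flask by the stabilised ylide (E-selective Wittig reaction); C4 is quaternary and cannot epimerise.

Step 7
Reactants: 11 methyl (2E,4S,8S,10E)-4-hydroxy-11-iodo-4,8,10-trimethyl-6-methylideneundeca-2,10-dienoate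
Product: 15 (3R,4aS,7aS)-3-[(2R,4E)-5-iodo-2,4-dimethylpent-4-en-1-yl]-3,4a-dimethyl-4,4a,7,7a-tetrahydro-3H-furo[3,2-c][1,2]dioxin-6-one, via silyl peroxide 12 (not isolated), via hydroperoxide 13 (not isolated), via dioxane hydroxy ester 14 (not isolated)
Conditions: Co(thd)2 (5 mol %; thd = 2,2,6,6-tetramethylheptane-3,5-dionate), O2 (1 atm), Et3SiH, ClCH2CH2Cl, rt; SiO2 pad; HCl (cat.), MeOH, 0 °C; then Et2NH, CF3CH2OH, rt; TsOH (cat.), CH2Cl2
Reagents that add atoms: dioxygen, O=O
Why: Telescoped Mukaiyama–Isayama hydroperoxysilylation (hydrogen-atom transfer to the 1,1-disubstituted alkene, O2 capture at C6), desilylation, 6-exo oxa-Michael addition of the hydroperoxide to the enoate in Et2NH/CF3CH2OH, and lactonisation of the C4 hydroxyl; C3 is set as S by C4 because only the cis-fused lactone can close and the oxa-Michael step is reversible, whereas C6 comes from an acyclic tertiary radical without control (about 1:1), so 6R-configured 15 is separated from its 6-epimer by chromatography here.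

Step 8
Reactants: 15 (3R,4aS,7aS)-3-[(2R,4E)-5-iodo-2,4-dimethylpent-4-en-1-yl]-3,4a-dimethyl-4,4a,7,7a-tetrahydro-3H-furo[3,2-c][1,2]dioxin-6-one; 16 1-phenylbut-2-yne
Product: 19 (3R,4aS,7aS)-3,4a-dimethyl-3-[(2R,4E,6E)-2,4,6-trimethyl-8-phenylocta-4,6-dien-1-yl]-4,4a,7,7a-tetrahydro-3H-furo[3,2-c][1,2]dioxin-6-one, via alkenylzirconocene 17 (not isolated), via alkenylzinc chloride 18 (not isolated)
Conditions: 16, Cp2Zr(H)Cl, THF, 40 °C; ZnCl2, 0 °C; then 15, Pd(PPh3)4 (5 mol %), THF, rt
Reagents that add atoms: none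
Why: Syn-hydrozirconation of the 2-alkyne places zirconium on the methyl-bearing carbon, and transmetalation to zinc followed by Negishi coupling with the vinyl iodide joins C11–C12 with retention of both alkene geometries; the dialkyl peroxide and lactone should tolerate zerovalent palladium and the mild organozinc at room temperature.

**Compound list**

1 | (R)-3-bromo-2-methylpropan-1-ol | OC[C@@H](C)CBr | starting material
2 | isopropenylmagnesium bromide, CH2=C(CH3)MgBr | CC(=C)[Mg]Br | starting material
3 | (S)-2,4-dimethylpent-4-en-1-ol | OC[C@@H](C)CC(C)=C | intermediate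
4 | (4S)-5-iodo-2,4-dimethylpent-1-ene | IC[C@@H](C)CC(C)=C | intermediate
5 | (4S)-2,4-dimethylhept-1-en-6-yne | C#CC[C@@H](C)CC(C)=C | intermediate
6 | dimethyl[(1E,4S)-2,4,6-trimethylhepta-1,6-dien-1-yl]alumane | C[Al](C)/C=C(\C)C[C@@H](C)CC(C)=C | intermediate
7 | (1E,4S)-1-iodo-2,4,6-trimethylhepta-1,6-diene | I/C=C(\C)C[C@@H](C)CC(C)=C | intermediate
8 | methyl pyruvate | CC(=O)C(=O)OC | starting material
9 | methyl (2S,6S,8E)-2-hydroxy-9-iodo-2,6,8-trimethyl-4-methylidenenon-8-enoate | I/C=C(\C)C[C@@H](C)CC(=C)C[C@](C)(O)C(=O)OC | intermediate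
10 | (2S,6S,8E)-2-hydroxy-9-iodo-2,6,8-trimethyl-4-methylidenenon-8-enal | I/C=C(\C)C[C@@H](C)CC(=C)C[C@](C)(O)C=O | intermediate
11 | methyl (2E,4S,8S,10E)-4-hydroxy-11-iodo-4,8,10-trimethyl-6-methylideneundeca-2,10-dienoate | I/C=C(\C)C[C@@H](C)CC(=C)C[C@](C)(O)/C=C/C(=O)OC | intermediate
12 | methyl (2E,4S,6R,8R,10E)-4-hydroxy-11-iodo-4,6,8,10-tetramethyl-6-[(triethylsilyl)peroxy]undeca-2,10-dienoate | I/C=C(\C)C[C@@H](C)C[C@](OO[Si](CC)(CC)CC)(C)C[C@](C)(O)/C=C/C(=O)OC | intermediate
13 | methyl (2E,4S,6R,8R,10E)-6-hydroperoxy-4-hydroxy-11-iodo-4,6,8,10-tetramethylundeca-2,10-dienoate | I/C=C(\C)C[C@@H](C)C[C@](OO)(C)C[C@](C)(O)/C=C/C(=O)OC | intermediate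
14 | methyl 2-[(3S,4S,6R)-4-hydroxy-6-[(2R,4E)-5-iodo-2,4-dimethylpent-4-en-1-yl]-4,6-dimethyl-1,2-dioxan-3-yl]acetate | I/C=C(\C)C[C@@H](C)C[C@]1(C)C[C@](C)(O)[C@H](CC(=O)OC)OO1 | intermediate
15 | (3R,4aS,7aS)-3-[(2R,4E)-5-iodo-2,4-dimethylpent-4-en-1-yl]-3,4a-dimethyl-4,4a,7,7a-tetrahydro-3H-furo[3,2-c][1,2]dioxin-6-one (cis-fused 1,2-dioxane/γ-lactone) | I/C=C(\C)C[C@@H](C)C[C@]1(C)C[C@]2(C)OC(=O)C[C@@H]2OO1 | intermediate
16 | 1-phenylbut-2-yne | CC#CCc1ccccc1 | starting material
17 | chloridobis(cyclopentadienyl)[(2E)-4-phenylbut-2-en-2-yl]zirconium (Zr trans to benzyl; cyclopentadienyl rings drawn σ-bonded) | C/C(=C\Cc1ccccc1)[Zr](Cl)(C1C=CC=C1)C1C=CC=C1 | intermediate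
18 | chlorido[(2E)-4-phenylbut-2-en-2-yl]zinc | C/C(=C\Cc1ccccc1)[Zn]Cl | intermediate
19 | (3R,4aS,7aS)-3,4a-dimethyl-3-[(2R,4E,6E)-2,4,6-trimethyl-8-phenylocta-4,6-dien-1-yl]-4,4a,7,7a-tetrahydro-3H-furo[3,2-c][1,2]dioxin-6-one (CNP0272658.1) | CC(=C\Cc1ccccc1)/C=C(\C)C[C@@H](C)C[C@]1(C)C[C@]2(C)OC(=O)C[C@@H]2OO1 | target

**Step count and risks**

Total step count: 8. Longest linear sequence: 8 steps (1 → 19).

Most likely to fail, first: step 7. Hydrogen-atom transfer has to pick the 1,1-disubstituted alkene over the enoate and the vinyl iodide, and the free hydroperoxide must survive traces of cobalt. C6 is formed without stereocontrol, so at best about half of the material becomes 15 and the 6-epimer cannot be recycled. The fallback sets out from 11 and replaces the radical oxygenation by ionic Markovnikov perhydrolysis: anhydrous H2O2 in Et2O with catalytic H2SO4 at 0 °C protonates the 1,1-disubstituted alkene and H2O2 captures the tertiary cation, giving hydroperoxide 13 directly with no cobalt, silane or radical near the vinyl iodide. It comes back to the route at 13, which is cyclised with Et2NH in CF3CH2OH as in step 7. It does not improve the C6 ratio, and it makes no compound outside the list (F0).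

Second: step 8. Hydrozirconation of 16 may give some of the regioisomeric alkenylzirconium, and the organometallics and palladium must leave the O–O bond alone. The fallback sets out from 15 and couples it by Suzuki–Miyaura reaction (Pd(dppf)Cl2, Cs2CO3, THF/H2O, rt) with 4,4,5,5-tetramethyl-2-[(2Z)-4-phenylbut-2-en-2-yl]-1,3,2-dioxaborolane F3. F3 is made regiospecifically by boron-Wittig olefination of phenylacetaldehyde with lithiated 1,1-bis(pinacolboryl)ethane (lithium 2,2,6,6-tetramethylpiperidide, THF, −78 °C), which is expected to place the aldehyde residue trans to the remaining boryl group. It comes back to the route at 19.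

Third: step 1. The copper-catalysed coupling of an alkenyl Grignard reagent with a β-branched bromide carrying a free alkoxide may be slow or give elimination. The fallback sets out from 1 and builds the isopropenyl group by acyl-anion alkylation and olefination instead. Compound 1 (deprotonated with n-BuLi) is alkylated with 2-lithio-2-methyl-1,3-dithiane in THF/DMPU to give (S)-2-methyl-3-(2-methyl-1,3-dithian-2-yl)propan-1-ol F1. MeI and CaCO3 in aqueous MeCN unmask (S)-5-hydroxy-4-methylpentan-2-one F2, and Wittig methylenation with excess Ph3P=CH2 returns to the route at 3.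

**Further compounds**

F0 | step 7 | none | none
F1 | step 1 | (S)-2-methyl-3-(2-methyl-1,3-dithian-2-yl)propan-1-ol | OC[C@@H](C)CC1(C)SCCCS1
F2 | step 1 | (S)-5-hydroxy-4-methylpentan-2-one | OC[C@@H](C)CC(C)=O
F3 | step 8 | 4,4,5,5-tetramethyl-2-[(2Z)-4-phenylbut-2-en-2-yl]-1,3,2-dioxaborolane (boron trans to benzyl) | C/C(=C\Cc1ccccc1)B1OC(C)(C)C(C)(C)O1
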